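All runs come from a simulation from invented constants, noise included.

**The easy step.** Start with what is easy: two mirror-image substrates sit in one flask, meeting the same reagent and the same single-handed free catalyst. Divide their two rates at one moment and those shared factors cancel. If each rate is first order in its own substrate, left rate over right rate is s[left-handed substrate]/[right-handed substrate], where s is the ratio of the two rate constants. Integrating, the fraction of right-handed substrate remaining equals the fraction of left-handed substrate remaining raised to the power 1/s.

| setting | north-west | birch | oak | larch |
|---|---|---|---|---|
| left-handed substrate | 0.50 M | 0.50 M | 0.50 M | 0.50 M |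
| right-handed substrate | 0.50 M | 0.50 M | 0.50 M | 0.50 M |
| reagent | 1 M | 1.00 M | 1.00 M | 1.00 M |
| free catalyst | 6 mM | 3.0 mM | 3.0 mM | 3.0 mM |
| temperature | 70 °C | 70 °C | 40 °C | 10 °C |
| remark | run made earlier |  |  |  |
| time |  | 50 h | 50 h | 50 h |

north-west run (percent of the left-handed substrate and right-handed substrate together charged)

| time / h | left-handed product / % | right-handed product / % |
|---|---|---|
| 1.33 | 6 | 3 |
| 3.00 | 9 | 0 |
| 4.00 | 13 | 3 |
| 6.00 | 16 | 2 |
| 8.00 | 16 | 4 |
| 10.0 | 21 | 4 |

(standard deviation of a reading: 1.5 percentage points)

* the best flask by share of left-handed product in all that became left-handed product or right-handed product; "all alike" if 1.5 percentage points covers them all (birch / oak / larch / all alike)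
* share of left-handed product in all that became left-handed product or right-handed product, birch
* share of left-handed product in all that became left-handed product or right-handed product, oak
* share of left-handed product in all that became left-handed product or right-handed product, larch

- free catalyst is single-handed; left-handed substrate and right-handed substrate are mirror images of each other, charged as a racemate, each of them at the stated concentration
- the earlier runs do not show what temperature does; that part of a forecast is a guess
- no earlier run changes the charge of free catalyst; that part of a forecast is a guess

**Reading s.** Each substrate is half of the charge, so north-west's last reading, at 10.0 h, gives s = 6.53, the left-handed rate constant over the right-handed one, the selectivity factor. It is a loose reading: a scatter of 1.5 percentage points sits on a right-handed figure of 4%.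

**The drift.** With equal charges, the first product is left-handed at a share of s/(s+1), here 86.7%. But left-handed substrate goes faster, so at that last reading s puts north-west's new product at 4.12 to one, and the collected share read there is 84.0%.

**My decision.** Birch has 2.50 times the catalyst-hours of that reading at the same temperature. So, if rate follows catalyst and the catalyst lasts, I expect birch below 84.0%. What cold does is a guess, but if it slows conversion, larch stays nearest 86.7%. I would charge larch.

**The forecast.** It gives 80% for birch, 86% for oak and 88% for larch, the last above my opening share, and it picks larch: “Larch is therefore best, but it yields very little”.

**The result.** The simulation gives 81.7% for birch, 83.7% for oak and 87.2% for larch, so larch leads. Larch also keeps the most left-handed substrate, 87% of its charge against 58% in oak and 51% in birch. Birch shares north-west's temperature, so put s to use there: at 50.0 h, with 51% of its left-handed and 89% of its right-handed substrate left, s puts birch's new product at about 3.72 to one. That is a reckoned share of 78.8% for birch's new product, poorer than the 81.7% birch has collected.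

    reagent + free catalyst → spent catalyst (k = 0.0690 M⁻¹ h⁻¹, Ea = 74.0 kJ mol⁻¹)
    reagent + free catalyst + left-handed substrate → free catalyst + left-handed product (k = 22.0 M⁻² h⁻¹, Ea = 42.0 kJ mol⁻¹)
    reagent + free catalyst + right-handed substrate → free catalyst + right-handed product (k = 3.80 M⁻² h⁻¹, Ea = 45.0 kJ mol⁻¹)
    reagent ⇌ dormant form (K = 1.30, k = 0.240 h⁻¹, Ea = 121 kJ mol⁻¹, ΔH = −52.0 kJ mol⁻¹)
    (constants at 70 °C)

**A second flask.** Larch stopped at 30 h keeps 92% of its left-handed substrate, and the power rule, with s carried unchanged from north-west's 70 °C to larch's 10 °C, then gives a share of 86.3%. The computed share is 87.5%.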